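**Retrosynthetic overview**
- Rings are lettered A (2,4,6-trihydroxyphenoxy end) to F (3,4,5-trihydroxyphenyl end). The route rests on ring A being a phloroglucinol whose C1, between the hydroxyl-bearing C2 and C6, holds the ether oxygen to C1 of ring B. Ring A is therefore a folded triketide with an aryloxy group on its terminal carbon.
- The fourteen hydroxyls come from twelve methyl ethers (BBr3). The key disconnection is the C1–C2 bond of ring A, which unfolds the arene to a 4-methoxy-6-(aryloxymethyl)-2-pyrone.
- The crowded A–O–B ether thereby becomes a CH2–O bond, made by Williamson alkylation of the B–F phenol with 6-(bromomethyl)-4-methoxy-2-pyrone.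
- The B–F phenol grows from 3,4,5-trimethoxyphenol (ring F) in four identical two-step cycles: Cu-catalysed coupling with 4-bromo-3,5-dimethoxybenzaldehyde, then Baeyer–Villiger conversion of CHO into OH.
- Ring order: F, E, D, C and B are bought as arenes and joined in that order. Ring A is the only ring built, and it is closed last.

Key step: step 11

Remark: the target has no stereocentre and its diaryl ether bonds rotate freely, so no stereocontrol is needed; the only descriptor in the route belongs to the double bond of the opened chain in the key step.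
Shorthand: "X–F" means rings X to F joined in a row. Each of rings B to E is a 3,5-dimethoxyphenyl ring whose C4 oxygen is bound to C1 of the next ring, and ring F is 3,4,5-trimethoxyphenyl. The named group (CHO, OCHO, OH and so on) sits on C1 of ring X.

Step 1
Reactants: 1 3,4,5-trimethoxyphenol (ring F); 2 4-bromo-3,5-dimethoxybenzaldehyde (ring unit)
Product: 3 3,5-dimethoxy-4-(3,4,5-trimethoxyphenoxy)benzaldehyde (E–F aldehyde)
Conditions: CuI (10 mol %), picolinic acid (20 mol %), K3PO4 (2 equiv), DMSO, 90 °C, Ar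
Reagents that add atoms: none
Why: Ullmann-type C–O coupling in which the unhindered phenoxide of 1 binds to picolinate-ligated monovalent copper, a catalyst system that tolerates aryl halides with two ortho substituents, while the para-formyl group of 2 eases activation of the C–Br bond.

Step 2
Reactants: 3 E–F aldehyde
Product: 5 3,5-dimethoxy-4-(3,4,5-trimethoxyphenoxy)phenol (E–F phenol), via E–F aryl formate 4 (not isolated)
Conditions: mCPBA (1.5 equiv), CH2Cl2, 0 °C to rt; crude formate, K2CO3 (cat.), MeOH, rt
Reagents that add atoms: mCPBA (3-chloroperbenzoic acid), OOC(=O)c1cccc(Cl)c1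
Why: Baeyer–Villiger oxidation in which the aryl group, enriched by its para-aryloxy donor, migrates in preference to hydride as it does in 3,4,5-trimethoxybenzaldehyde, followed by mild methanolysis of the labile aryl formate that leaves all ethers untouched.

Step 3
Reactants: 5 E–F phenol; 2 4-bromo-3,5-dimethoxybenzaldehyde
Product: 6 4-[3,5-dimethoxy-4-(3,4,5-trimethoxyphenoxy)phenoxy]-3,5-dimethoxybenzaldehyde (D–F aldehyde)
Conditions: CuI (10 mol %), picolinic acid (20 mol %), K3PO4 (2 equiv), DMSO, 90 °C, Ar
Reagents that add atoms: none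
Why: Ullmann-type C–O coupling as in step 1, since the phenol of 5 has two ortho hydrogens and the same electronic character as 1, so the reacting end is unchanged by the longer chain.

Step 4
Reactants: 6 D–F aldehyde
Product: 8 4-[3,5-dimethoxy-4-(3,4,5-trimethoxyphenoxy)phenoxy]-3,5-dimethoxyphenol (D–F phenol), via D–F aryl formate 7 (not isolated)
Conditions: mCPBA (1.5 equiv), CH2Cl2, 0 °C to rt; crude formate, K2CO3 (cat.), MeOH, rt
Reagents that add atoms: mCPBA (3-chloroperbenzoic acid), OOC(=O)c1cccc(Cl)c1
Why: Baeyer–Villiger oxidation and formate methanolysis as in step 2, confined to the formyl-bearing ring D because the other rings carry only ether groups.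

Step 5
Reactants: 8 D–F phenol; 2 4-bromo-3,5-dimethoxybenzaldehyde
Product: 9 4-{4-[3,5-dimethoxy-4-(3,4,5-trimethoxyphenoxy)phenoxy]-3,5-dimethoxyphenoxy}-3,5-dimethoxybenzaldehyde (C–F aldehyde)
Conditions: CuI (10 mol %), picolinic acid (20 mol %), K3PO4 (2 equiv), DMSO, 90 °C, Ar
Reagents that add atoms: none
Why: Ullmann-type C–O coupling of an unhindered phenoxide with the formyl-activated bromide, identical at the reacting atoms to steps 1 and 3.

Step 6
Reactants: 9 C–F aldehyde
Product: 11 C–F phenol (tetramer, OH on C1 of ring C), via C–F aryl formate 10 (not isolated)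
Conditions: mCPBA (1.5 equiv), CH2Cl2, 0 °C to rt; crude formate, K2CO3 (cat.), MeOH, rt
Reagents that add atoms: mCPBA (3-chloroperbenzoic acid), OOC(=O)c1cccc(Cl)c1
Why: Baeyer–Villiger oxidation with aryl migration driven by the para-aryloxy group of ring C, then transesterification of the formate with methanol.

Step 7
Reactants: 11 C–F phenol; 2 4-bromo-3,5-dimethoxybenzaldehyde
Product: 12 B–F aldehyde (pentamer, CHO on C1 of ring B)
Conditions: CuI (15 mol %), picolinic acid (30 mol %), K3PO4 (2 equiv), DMSO, 100 °C, Ar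
Reagents that add atoms: none
Why: Ullmann-type C–O coupling as before, with a slightly higher catalyst loading and temperature to offset the lower molar concentration and solubility of the tetramer.

Step 8
Reactants: 12 B–F aldehyde
Product: 14 B–F phenol (pentamer, OH on C1 of ring B), via B–F aryl formate 13 (not isolated)
Conditions: mCPBA (1.5 equiv), CH2Cl2, 0 °C to rt; crude formate, K2CO3 (cat.), MeOH/THF, rt
Reagents that add atoms: mCPBA (3-chloroperbenzoic acid), OOC(=O)c1cccc(Cl)c1
Why: Baeyer–Villiger oxidation and formate methanolysis as in steps 2, 4 and 6, which frees the unhindered phenol needed for the alkylation.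

Step 9
Reactants: 15 4-methoxy-6-methyl-2H-pyran-2-one
Product: 16 6-(bromomethyl)-4-methoxy-2H-pyran-2-one
Conditions: NBS (1.05 equiv), (PhCO2)2 (cat.), CCl4 or PhCF3, reflux
Reagents that add atoms: N-bromosuccinimide, O=C1CCC(=O)N1Br
Why: Wohl–Ziegler bromination, known for this pyrone, in which radical-chain conditions in a non-polar solvent direct hydrogen abstraction to the C6 methyl group (radical delocalised over the pyrone diene) and suppress ionic bromination at C3.

Step 10
Reactants: 14 B–F phenol; 16 6-(bromomethyl)-4-methoxy-2H-pyran-2-one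
Product: 17 4-methoxy-6-[(B–F aryloxy)methyl]-2H-pyran-2-one
Conditions: K2CO3 (1.5 equiv), DMF, rt to 40 °C
Reagents that add atoms: none
Why: Williamson ether synthesis, an SN2 displacement by an unhindered phenoxide on a primary allylic-type bromide under a carbonate base too weak to open the pyrone.

Step 11
Reactants: 17 4-methoxy-6-[(B–F aryloxy)methyl]-2H-pyran-2-one
Product: 20 2-(B–F aryloxy)-5-methoxybenzene-1,3-diol (A–F hexamer in which ring A is a 5-methoxyresorcinol), via opened keto ester 18 (not isolated), via cyclohexenedione tautomer 19 (not isolated)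
Conditions: NaOMe (10 equiv), dry MeOH/1,4-dioxane, sealed tube, 150–170 °C, Ar; then 1 M HCl, 0 °C
Reagents that add atoms: sodium methoxide, [Na+].[O-]C (its methoxy group is held only in 18 and leaves again on closure; none of its atoms stay in 20)
Why: Methoxide adds to the lactone carbonyl of 17 and opens the ring to methyl hexenoate 18, whose C2=C3 double bond keeps the geometry of the pyrone and so holds the ester and the aryloxyacetonyl arm on the same side. The more stable dienolate at C4 of 18 can only fall back to the pyrone by O-acylation, whereas the less populated enolate at C6, made more accessible by the attached aryloxy oxygen, attacks the ester carbon in an intramolecular Claisen closure of 6-(enolendo)-exo-trig type (geometrically allowed for six-membered rings), forms the C1–C2 bond of ring A and expels methoxide to give 19. Dione 19 enolises at once and is stored as the resorcinolate of 20, so that every reversible event, including pyrone reclosure and methoxide exchange at the vinylogous ester carbon (degenerate in NaOMe/MeOH), drains into the arene. The closest known reaction is the isomerisation of the parent pyrone 15 to 5-methoxyresorcinol under forcing NaOMe/MeOH conditions, from which this case differs only by the aryloxy group on the nucleophilic carbon. No stereocentre remains, as the one at the aryloxy-bearing carbon of 19 is erased by enolisation. The step needs C- over O-acylation, secured by the aromatic phenoxide sink, and retention of the CH–OAr bond, secured by the poor leaving-group ability of the electron-rich aryloxide and by an anhydrous medium that excludes saponification and decarboxylation of 18.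

Step 12
Reactants: 20 A–F hexamer with a 5-methoxyresorcinol ring A
Product: 21 target, CNP0187343.0 (A–F hexamer with fourteen free hydroxyl groups)
Conditions: BBr3 (30 equiv), CH2Cl2, −78 °C to rt, Ar; then ice-water, EtOAc extraction under Ar
Reagents that add atoms: none
Why: Lewis-acid ether cleavage in which BBr3 binds each methoxy oxygen and bromide attacks the methyl carbon by SN2, while the diaryl ether oxygens offer no sp3 carbon and stay intact, and hydrolysis of the aryl borates frees all twelve masked hydroxyls.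

**Compound list**
1 | 3,4,5-trimethoxyphenol | COc1cc(O)cc(OC)c1OC | starting material
2 | 4-bromo-3,5-dimethoxybenzaldehyde | COc1cc(C=O)cc(OC)c1Br | starting material
3 | 3,5-dimethoxy-4-(3,4,5-trimethoxyphenoxy)benzaldehyde (E–F aldehyde) | O=Cc1cc(OC)c(Oc2cc(OC)c(OC)c(OC)c2)c(OC)c1 | intermediate
4 | 3,5-dimethoxy-4-(3,4,5-trimethoxyphenoxy)phenyl formate (E–F aryl formate, not isolated) | O=COc1cc(OC)c(Oc2cc(OC)c(OC)c(OC)c2)c(OC)c1 | intermediate
5 | 3,5-dimethoxy-4-(3,4,5-trimethoxyphenoxy)phenol (E–F phenol) | Oc1cc(OC)c(Oc2cc(OC)c(OC)c(OC)c2)c(OC)c1 | intermediate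
6 | D–F aldehyde | O=Cc1cc(OC)c(Oc2cc(OC)c(Oc3cc(OC)c(OC)c(OC)c3)c(OC)c2)c(OC)c1 | intermediate
7 | D–F aryl formate (not isolated) | O=COc1cc(OC)c(Oc2cc(OC)c(Oc3cc(OC)c(OC)c(OC)c3)c(OC)c2)c(OC)c1 | intermediate
8 | D–F phenol | Oc1cc(OC)c(Oc2cc(OC)c(Oc3cc(OC)c(OC)c(OC)c3)c(OC)c2)c(OC)c1 | intermediate
9 | C–F aldehyde | O=Cc1cc(OC)c(Oc2cc(OC)c(Oc3cc(OC)c(Oc4cc(OC)c(OC)c(OC)c4)c(OC)c3)c(OC)c2)c(OC)c1 | intermediate
10 | C–F aryl formate (not isolated) | O=COc1cc(OC)c(Oc2cc(OC)c(Oc3cc(OC)c(Oc4cc(OC)c(OC)c(OC)c4)c(OC)c3)c(OC)c2)c(OC)c1 | intermediate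
11 | C–F phenol | Oc1cc(OC)c(Oc2cc(OC)c(Oc3cc(OC)c(Oc4cc(OC)c(OC)c(OC)c4)c(OC)c3)c(OC)c2)c(OC)c1 | intermediate
12 | B–F aldehyde | O=Cc1cc(OC)c(Oc2cc(OC)c(Oc3cc(OC)c(Oc4cc(OC)c(Oc5cc(OC)c(OC)c(OC)c5)c(OC)c4)c(OC)c3)c(OC)c2)c(OC)c1 | intermediate
13 | B–F aryl formate (not isolated) | O=COc1cc(OC)c(Oc2cc(OC)c(Oc3cc(OC)c(Oc4cc(OC)c(Oc5cc(OC)c(OC)c(OC)c5)c(OC)c4)c(OC)c3)c(OC)c2)c(OC)c1 | intermediate
14 | B–F phenol | Oc1cc(OC)c(Oc2cc(OC)c(Oc3cc(OC)c(Oc4cc(OC)c(Oc5cc(OC)c(OC)c(OC)c5)c(OC)c4)c(OC)c3)c(OC)c2)c(OC)c1 | intermediate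
15 | 4-methoxy-6-methyl-2H-pyran-2-one | COC1=CC(=O)OC(C)=C1 | starting material
16 | 6-(bromomethyl)-4-methoxy-2H-pyran-2-one | COC1=CC(=O)OC(CBr)=C1 | intermediate
17 | 4-methoxy-6-[(B–F aryloxy)methyl]-2H-pyran-2-one | COC1=CC(=O)OC(COc2cc(OC)c(Oc3cc(OC)c(Oc4cc(OC)c(Oc5cc(OC)c(Oc6cc(OC)c(OC)c(OC)c6)c(OC)c5)c(OC)c4)c(OC)c3)c(OC)c2)=C1 | intermediate
18 | methyl (E)-6-(B–F aryloxy)-3-methoxy-5-oxohex-2-enoate, ester and C4 on the same side of the double bond (not isolated) | COC(=O)/C=C(/OC)CC(=O)COc1cc(OC)c(Oc2cc(OC)c(Oc3cc(OC)c(Oc4cc(OC)c(Oc5cc(OC)c(OC)c(OC)c5)c(OC)c4)c(OC)c3)c(OC)c2)c(OC)c1 | intermediate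
19 | 2-(B–F aryloxy)-5-methoxycyclohex-4-ene-1,3-dione, racemic and configurationally labile at C2 (not isolated) | COC1=CC(=O)C(Oc2cc(OC)c(Oc3cc(OC)c(Oc4cc(OC)c(Oc5cc(OC)c(Oc6cc(OC)c(OC)c(OC)c6)c(OC)c5)c(OC)c4)c(OC)c3)c(OC)c2)C(=O)C1 | intermediate
20 | 2-(B–F aryloxy)-5-methoxybenzene-1,3-diol (A–F hexamer, ring A as 5-methoxyresorcinol) | COc1cc(O)c(Oc2cc(OC)c(Oc3cc(OC)c(Oc4cc(OC)c(Oc5cc(OC)c(Oc6cc(OC)c(OC)c(OC)c6)c(OC)c5)c(OC)c4)c(OC)c3)c(OC)c2)c(O)c1 | intermediate
21 | CNP0187343.0, A–F hexamer with fourteen hydroxyl groups | Oc1cc(O)c(Oc2cc(O)c(Oc3cc(O)c(Oc4cc(O)c(Oc5cc(O)c(Oc6cc(O)c(O)c(O)c6)c(O)c5)c(O)c4)c(O)c3)c(O)c2)c(O)c1 | target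

**Step count**
- Total: 12 steps.
- Longest linear sequence: 11 steps (steps 1–8, 10, 11, 12). Step 9 is a one-step branch.

**Steps most likely to fail**

1. **Step 11.**
   - At the temperature needed, three processes may outrun the C-acylation: retro-Claisen fragmentation of the opened chain by methoxide attack on the activated ketone, expulsion of aryloxide from the C4 enolate, or plain return to the pyrone.
   - Partial loss of aryl methyl groups would not matter, since all of them fall in step 12.
   - Fallback: ring A is brought in as a preformed arene. The fallback sets out from 14, which is coupled once more with 2 under the conditions of step 7 to give the A–F aldehyde F1.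
   - Baeyer–Villiger oxidation with mCPBA gives the A–F aryl formate F2, and catalytic K2CO3 in MeOH frees the A–F phenol F3, in which ring A is a 4-hydroxy-2,6-dimethoxyphenoxy group.
   - BBr3 in CH2Cl2 then cleaves its thirteen methyl ethers, and the fallback comes back to the route at 21.

2. **Step 7.**
   - Activation of the C–Br bond between two methoxy groups may become too slow as the phenol partner grows and dissolves less well, so that hydrodebromination of 2 and oxidative decay of the phenoxide take over.
   - Fallback: the polarity of the coupling is reversed, so that the hindered oxygen acts as the nucleophile. The fallback sets out from 11, and Tf2O with pyridine in CH2Cl2 gives the C–F aryl triflate F4.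
   - Miyaura borylation (B2pin2, Pd(dppf)Cl2, KOAc, dioxane, 85 °C) gives the C–F pinacol boronate F5, and NaIO4 with NH4OAc in aqueous acetone gives the C–F boronic acid F6.
   - Chan–Lam coupling of F6 with commercial syringaldehyde (4-hydroxy-3,5-dimethoxybenzaldehyde) then follows, using Cu(OAc)2, pyridine and 4 Å molecular sieves in CH2Cl2 under air at rt. This reaction type accepts phenols with two ortho substituents. It returns to the route at 12.

3. **Step 12.**
   - Cleavage may stop short because partly demethylated boron aryloxides precipitate from CH2Cl2.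
   - The very polar polyphenol may also be lost to air oxidation or to adsorption during isolation.
   - Fallback: purification is moved to a protected derivative. The fallback sets out from 20, which is treated with BBr3 as before, and the crude product is acetylated at once (Ac2O, pyridine, DMAP cat.) to the tetradecaacetate F7.
   - F7 can be separated on silica gel from incompletely demethylated material.
   - Acid-catalysed methanolysis (HCl generated from a little AcCl in degassed MeOH, rt to 40 °C, Ar) and evaporation of the volatiles return to the route at 21.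

**Further compounds**
F1 | step 11 | A–F aldehyde (ring A as 4-formyl-2,6-dimethoxyphenoxy) | O=Cc1cc(OC)c(Oc2cc(OC)c(Oc3cc(OC)c(Oc4cc(OC)c(Oc5cc(OC)c(Oc6cc(OC)c(OC)c(OC)c6)c(OC)c5)c(OC)c4)c(OC)c3)c(OC)c2)c(OC)c1
F2 | step 11 | A–F aryl formate | O=COc1cc(OC)c(Oc2cc(OC)c(Oc3cc(OC)c(Oc4cc(OC)c(Oc5cc(OC)c(Oc6cc(OC)c(OC)c(OC)c6)c(OC)c5)c(OC)c4)c(OC)c3)c(OC)c2)c(OC)c1
F3 | step 11 | A–F phenol (ring A as 4-hydroxy-2,6-dimethoxyphenoxy) | Oc1cc(OC)c(Oc2cc(OC)c(Oc3cc(OC)c(Oc4cc(OC)c(Oc5cc(OC)c(Oc6cc(OC)c(OC)c(OC)c6)c(OC)c5)c(OC)c4)c(OC)c3)c(OC)c2)c(OC)c1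
F4 | step 7 | C–F aryl triflate | O=S(=O)(Oc1cc(OC)c(Oc2cc(OC)c(Oc3cc(OC)c(Oc4cc(OC)c(OC)c(OC)c4)c(OC)c3)c(OC)c2)c(OC)c1)C(F)(F)F
F5 | step 7 | C–F pinacol boronate | CC1(C)OB(OC1(C)C)c1cc(OC)c(Oc2cc(OC)c(Oc3cc(OC)c(Oc4cc(OC)c(OC)c(OC)c4)c(OC)c3)c(OC)c2)c(OC)c1
F6 | step 7 | C–F boronic acid | OB(O)c1cc(OC)c(Oc2cc(OC)c(Oc3cc(OC)c(Oc4cc(OC)c(OC)c(OC)c4)c(OC)c3)c(OC)c2)c(OC)c1
F7 | step 12 | tetradecaacetate of 21 | CC(=O)Oc1cc(OC(C)=O)c(Oc2cc(OC(C)=O)c(Oc3cc(OC(C)=O)c(Oc4cc(OC(C)=O)c(Oc5cc(OC(C)=O)c(Oc6cc(OC(C)=O)c(OC(C)=O)c(OC(C)=O)c6)c(OC(C)=O)c5)c(OC(C)=O)c4)c(OC(C)=O)c3)c(OC(C)=O)c2)c(OC(C)=O)c1
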